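The route rests on cutting two neighbouring bonds of ring A together: O1–C8a and C8–CHO. Because the pyran oxygen on C8a and the formyl group on C8 are ortho to each other, both can be delivered across a C8–C8a aryne, which also tells C8 apart from the electronically similar C6. In one operation a hindered lithium amide turns an aryl triflate into that aryne, the side-chain alkoxide closes the pyran ring, and the C8 aryllithium left behind is formylated by DMF. The precursor is an open-chain (R)-2-aryl-3-arylpropan-1-ol whose ring A carries the triflate, the C7 MOM ether and the C5 methoxy group; an Evans alkylation sets its stereocentre.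

Key step: step 12

Remark: atoms are numbered as in the chromane (O1, C2–C4, C4a, C5–C8, C8a; primes for ring B); by CIP analysis (CH2O > aryl > CH2Ar > H) the target, the open-chain alcohol and the alkylated imide are all (R) at the carbon that becomes C3, which calls for the (R)-configured 4-benzyloxazolidinone.

Step 1
Reactants: 1 2,4-dihydroxy-6-methoxybenzaldehyde
Product: 2 2-hydroxy-6-methoxy-4-(methoxymethoxy)benzaldehyde
Conditions: MOMCl (1.05 equiv), i-Pr2NEt, CH2Cl2, 0 °C
Reagents that add atoms: chloromethyl methyl ether (MOMCl), COCCl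
Why: Williamson-type O-alkylation (MOM protection) should take the 4-OH selectively, since it is the more acidic and freely accessible phenol while the 2-OH is held in a hydrogen bond to the aldehyde.

Step 2
Reactants: 2 2-hydroxy-6-methoxy-4-(methoxymethoxy)benzaldehyde
Product: 3 2-formyl-3-methoxy-5-(methoxymethoxy)phenyl trifluoromethanesulfonate
Conditions: Tf2O, pyridine, CH2Cl2, 0 °C
Reagents that add atoms: trifluoromethanesulfonic anhydride (Tf2O), O=S(=O)(OS(=O)(=O)C(F)(F)F)C(F)(F)F
Why: O-sulfonylation of the remaining phenol (aryl triflate formation) under pyridine buffering should leave the MOM acetal and the aldehyde intact at 0 °C.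

Step 3
Reactants: 3 2-formyl-3-methoxy-5-(methoxymethoxy)phenyl trifluoromethanesulfonate
Product: 4 2-(hydroxymethyl)-3-methoxy-5-(methoxymethoxy)phenyl trifluoromethanesulfonate
Conditions: NaBH4, THF/MeOH, 0 °C
Reagents that add atoms: none
Why: Borohydride reduction of the aryl aldehyde is chemoselective because aryl triflates and MOM ethers are inert to NaBH4 at 0 °C.

Step 4
Reactants: 4 2-(hydroxymethyl)-3-methoxy-5-(methoxymethoxy)phenyl trifluoromethanesulfonate
Product: 5 2-(bromomethyl)-3-methoxy-5-(methoxymethoxy)phenyl trifluoromethanesulfonate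
Conditions: CBr4, PPh3, CH2Cl2, 0 °C
Reagents that add atoms: carbon tetrabromide, BrC(Br)(Br)Br
Why: The Appel reaction brominates the benzylic alcohol under neutral conditions that spare the acetal, and the electron-withdrawing ortho triflate should temper ionisation of the otherwise electron-rich benzylic bromide, which is used without storage.

Step 5
Reactants: 6 resorcinol
Product: 7 1,3-bis(methoxymethoxy)benzene
Conditions: MOMCl (2.4 equiv), i-Pr2NEt, CH2Cl2, 0 °C to rt
Reagents that add atoms: chloromethyl methyl ether (MOMCl), COCCl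
Why: Double Williamson-type MOM protection of both phenols installs the directing groups needed for the two metalations that follow.

Step 6
Reactants: 7 1,3-bis(methoxymethoxy)benzene; 8 prenyl bromide
Product: 10 1,3-bis(methoxymethoxy)-2-(3-methylbut-2-en-1-yl)benzene, via C2 aryllithium 9 (not isolated)
Conditions: n-BuLi, TMEDA, THF, 0 °C; then CuBr·SMe2 (10 mol %), 8, −78 °C to rt
Reagents that add atoms: none
Why: Directed ortho-metalation occurs at C2, the position flanked by both MOM ethers, and copper-catalysed SN2 allylation of the aryllithium at the primary carbon of the bromide should give the linear prenyl arene.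

Step 7
Reactants: 10 1,3-bis(methoxymethoxy)-2-(3-methylbut-2-en-1-yl)benzene
Product: 12 2-[2,4-bis(methoxymethoxy)-3-(3-methylbut-2-en-1-yl)phenyl]ethan-1-ol, via C4 aryllithium 11 (not isolated)
Conditions: n-BuLi, TMEDA, THF, 0 °C; then ethylene oxide, −78 °C to rt; H2O
Reagents that add atoms: ethylene oxide (oxirane), C1CO1
Why: A second directed ortho-metalation, now next to one MOM ether (C4 and C6 are equivalent by symmetry), is followed by ring opening of the epoxide by the aryllithium to give the 2-arylethanol.

Step 8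
Reactants: 12 2-[2,4-bis(methoxymethoxy)-3-(3-methylbut-2-en-1-yl)phenyl]ethan-1-ol
Product: 14 2-[2,4-bis(methoxymethoxy)-3-(3-methylbut-2-en-1-yl)phenyl]acetic acid, via arylacetaldehyde 13 (not isolated)
Conditions: TEMPO (cat.), PhI(OAc)2, MeCN/H2O, rt
Reagents that add atoms: water, O
Why: Nitroxyl-catalysed oxidation takes the primary alcohol through the aldehyde and its hydrate to the acid and should not touch the trisubstituted alkene, the acetals or the electron-rich ring.

Step 9
Reactants: 14 2-[2,4-bis(methoxymethoxy)-3-(3-methylbut-2-en-1-yl)phenyl]acetic acid; 15 (R)-4-benzyloxazolidin-2-one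
Product: 17 (4R)-4-benzyl-3-{2-[2,4-bis(methoxymethoxy)-3-(3-methylbut-2-en-1-yl)phenyl]acetyl}oxazolidin-2-one, via mixed pivalic anhydride 16 (not isolated)
Conditions: PivCl, Et3N, THF, −20 °C; then 15, LiCl, rt
Reagents that add atoms: none
Why: N-acylation of the oxazolidinone through the mixed anhydride under LiCl/Et3N activation is a mild one-pot imide formation that attacks the less hindered arylacetyl carbonyl.

Step 10
Reactants: 17 (4R)-4-benzyl-3-{2-[2,4-bis(methoxymethoxy)-3-(3-methylbut-2-en-1-yl)phenyl]acetyl}oxazolidin-2-one; 5 2-(bromomethyl)-3-methoxy-5-(methoxymethoxy)phenyl trifluoromethanesulfonate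
Product: 19 (4R)-4-benzyl-3-{(2R)-2-[2,4-bis(methoxymethoxy)-3-(3-methylbut-2-en-1-yl)phenyl]-3-[2-methoxy-4-(methoxymethoxy)-6-(trifluoromethylsulfonyloxy)phenyl]propanoyl}oxazolidin-2-one, via sodium Z-enolate 18 (not isolated)
Conditions: NaN(SiMe3)2, THF, −78 °C; then 5, −78 to −40 °C
Reagents that add atoms: none
Why: In this Evans asymmetric alkylation the chelated Z-enolate is shielded on one face by the benzyl group of the (R)-auxiliary, so the benzylic bromide enters from the opposite face and sets the (R) centre that becomes C3.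

Step 11
Reactants: 19 (4R)-4-benzyl-3-{(2R)-2-[2,4-bis(methoxymethoxy)-3-(3-methylbut-2-en-1-yl)phenyl]-3-[2-methoxy-4-(methoxymethoxy)-6-(trifluoromethylsulfonyloxy)phenyl]propanoyl}oxazolidin-2-one
Product: 20 2-{(2R)-2-[2,4-bis(methoxymethoxy)-3-(3-methylbut-2-en-1-yl)phenyl]-3-hydroxypropyl}-3-methoxy-5-(methoxymethoxy)phenyl trifluoromethanesulfonate
Conditions: LiBH4, H2O (1 equiv), Et2O, 0 °C
Reagents that add atoms: none
Why: Reductive cleavage of the imide by LiBH4 at the exocyclic carbonyl gives the primary alcohol and the recoverable auxiliary without touching the aryl triflate, and the stereocentre is no longer activated once the carbonyl is gone.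

Step 12
Reactants: 20 2-{(2R)-2-[2,4-bis(methoxymethoxy)-3-(3-methylbut-2-en-1-yl)phenyl]-3-hydroxypropyl}-3-methoxy-5-(methoxymethoxy)phenyl trifluoromethanesulfonate
Product: 25 (3R)-3-[2,4-bis(methoxymethoxy)-3-(3-methylbut-2-en-1-yl)phenyl]-5-methoxy-7-(methoxymethoxy)chromane-8-carbaldehyde, via C8-lithiated triflate 21 (not isolated), via C8–C8a aryne 22 (not isolated), via C8 aryllithium 23 (not isolated), via lithium hemiaminal alkoxide 24 (not isolated)
Conditions: lithium 2,2,6,6-tetramethylpiperidide (LiTMP, 2.3 equiv), THF, −78 to −40 °C (20 added to the base); then DMF, −78 °C to rt; H2O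
Reagents that add atoms: N,N-dimethylformamide (DMF), CN(C)C=O
Why: LiTMP deprotonates the hydroxyl group and then the C8 hydrogen, the most acidic ring proton because it sits between the triflate and the C7 MOM ether, and dilithio species 21 expels lithium triflate to give the C8–C8a aryne 22. The tethered alkoxide adds to C8a in a 6-exo-dig-type closure of the pyran ring (the aryne bond stays exocyclic to the new ring), which forms O1–C8a and leaves aryllithium 23 at C8; DMF then acylates 23 to hemiaminal alkoxide 24, which releases the aldehyde on aqueous work-up. The closest known reaction type is base-induced aryne formation from aryl triflates followed by nucleophilic addition and electrophilic quench of the ortho-functionalised aryllithium, here in its intramolecular alkoxide variant that is an established entry to chromans. No stereocentre is created, and the existing one (C3) bears no acidifying group and is not touched. The regiochemistry of addition is secured twice over: only attack at C8a gives a six-membered ring, and the inductively withdrawing C7 oxygen polarises the aryne so that charge builds up at C8, where the MOM oxygen and O1 then hold the lithium, so C6 is never involved. The hindered amide is chosen because it does not add to the aryne and its conjugate acid is too weak to protonate 23 before DMF arrives, inverse addition at −78 °C keeps the alkoxide from attacking the sulfonyl group, and the donor-substituted ring should favour loss of triflate from 21 over anionic thia-Fries migration, which is the selectivity the step depends on.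

Step 13
Reactants: 25 (3R)-3-[2,4-bis(methoxymethoxy)-3-(3-methylbut-2-en-1-yl)phenyl]-5-methoxy-7-(methoxymethoxy)chromane-8-carbaldehyde
Product: 26 (3R)-3-[2,4-dihydroxy-3-(3-methylbut-2-en-1-yl)phenyl]-7-hydroxy-5-methoxychromane-8-carbaldehyde
Conditions: HCl (1 M in MeOH), rt to 40 °C
Reagents that add atoms: none
Why: Acid-catalysed acetal solvolysis removes the three MOM ethers as dimethoxymethane, and dilute acid with short exposure is chosen so that the prenyl double bond is not protonated.

Compound list
1 | 2,4-dihydroxy-6-methoxybenzaldehyde | COc1cc(O)cc(O)c1C=O | starting material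
2 | 2-hydroxy-6-methoxy-4-(methoxymethoxy)benzaldehyde | COCOc1cc(O)c(C=O)c(OC)c1 | intermediate
3 | 2-formyl-3-methoxy-5-(methoxymethoxy)phenyl trifluoromethanesulfonate | COCOc1cc(OC)c(C=O)c(OS(=O)(=O)C(F)(F)F)c1 | intermediate
4 | 2-(hydroxymethyl)-3-methoxy-5-(methoxymethoxy)phenyl trifluoromethanesulfonate | COCOc1cc(OC)c(CO)c(OS(=O)(=O)C(F)(F)F)c1 | intermediate
5 | 2-(bromomethyl)-3-methoxy-5-(methoxymethoxy)phenyl trifluoromethanesulfonate | COCOc1cc(OC)c(CBr)c(OS(=O)(=O)C(F)(F)F)c1 | intermediate
6 | resorcinol (benzene-1,3-diol) | Oc1cccc(O)c1 | starting material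
7 | 1,3-bis(methoxymethoxy)benzene | COCOc1cccc(OCOC)c1 | intermediate
8 | prenyl bromide (1-bromo-3-methylbut-2-ene) | CC(C)=CCBr | starting material
9 | 2,6-bis(methoxymethoxy)phenyllithium | [Li]c1c(OCOC)cccc1OCOC | intermediate
10 | 1,3-bis(methoxymethoxy)-2-(3-methylbut-2-en-1-yl)benzene | COCOc1cccc(OCOC)c1CC=C(C)C | intermediate
11 | 2,4-bis(methoxymethoxy)-3-(3-methylbut-2-en-1-yl)phenyllithium | [Li]c1ccc(OCOC)c(CC=C(C)C)c1OCOC | intermediate
12 | 2-[2,4-bis(methoxymethoxy)-3-(3-methylbut-2-en-1-yl)phenyl]ethan-1-ol | OCCc1ccc(OCOC)c(CC=C(C)C)c1OCOC | intermediate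
13 | 2-[2,4-bis(methoxymethoxy)-3-(3-methylbut-2-en-1-yl)phenyl]acetaldehyde | O=CCc1ccc(OCOC)c(CC=C(C)C)c1OCOC | intermediate
14 | 2-[2,4-bis(methoxymethoxy)-3-(3-methylbut-2-en-1-yl)phenyl]acetic acid | OC(=O)Cc1ccc(OCOC)c(CC=C(C)C)c1OCOC | intermediate
15 | (R)-4-benzyloxazolidin-2-one | O=C1N[C@H](Cc2ccccc2)CO1 | starting material
16 | mixed anhydride of acid 14 and pivalic acid | CC(C)(C)C(=O)OC(=O)Cc1ccc(OCOC)c(CC=C(C)C)c1OCOC | intermediate
17 | (4R)-4-benzyl-3-{2-[2,4-bis(methoxymethoxy)-3-(3-methylbut-2-en-1-yl)phenyl]acetyl}oxazolidin-2-one | O=C(Cc1ccc(OCOC)c(CC=C(C)C)c1OCOC)N1[C@H](Cc2ccccc2)COC1=O | intermediate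
18 | sodium (Z)-enolate of imide 17 (O–Na and aryl cis) | [Na]O/C(=C\c1ccc(OCOC)c(CC=C(C)C)c1OCOC)N1[C@H](Cc2ccccc2)COC1=O | intermediate
19 | (4R)-4-benzyl-3-{(2R)-2-[2,4-bis(methoxymethoxy)-3-(3-methylbut-2-en-1-yl)phenyl]-3-[2-methoxy-4-(methoxymethoxy)-6-(trifluoromethylsulfonyloxy)phenyl]propanoyl}oxazolidin-2-one | COc1cc(OCOC)cc(OS(=O)(=O)C(F)(F)F)c1C[C@H](c1ccc(OCOC)c(CC=C(C)C)c1OCOC)C(=O)N1[C@H](Cc2ccccc2)COC1=O | intermediate
20 | 2-{(2R)-2-[2,4-bis(methoxymethoxy)-3-(3-methylbut-2-en-1-yl)phenyl]-3-hydroxypropyl}-3-methoxy-5-(methoxymethoxy)phenyl trifluoromethanesulfonate | COc1cc(OCOC)cc(OS(=O)(=O)C(F)(F)F)c1C[C@H](c1ccc(OCOC)c(CC=C(C)C)c1OCOC)CO | intermediate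
21 | lithium alkoxide of 20 lithiated at the ring carbon between the triflate and the MOM ether (future C8) | COc1cc(OCOC)c([Li])c(OS(=O)(=O)C(F)(F)F)c1C[C@H](c1ccc(OCOC)c(CC=C(C)C)c1OCOC)CO[Li] | intermediate
22 | lithium (2R)-2-[2,4-bis(methoxymethoxy)-3-(3-methylbut-2-en-1-yl)phenyl]-3-[2-methoxy-4-(methoxymethoxy)-5,6-didehydrophenyl]propan-1-olate (C8–C8a aryne) | COC1=C(C[C@H](c2ccc(OCOC)c(CC=C(C)C)c2OCOC)CO[Li])C#CC(OCOC)=C1 | intermediate
23 | (3R)-3-[2,4-bis(methoxymethoxy)-3-(3-methylbut-2-en-1-yl)phenyl]-8-lithio-5-methoxy-7-(methoxymethoxy)chromane | COc1cc(OCOC)c([Li])c2c1C[C@H](c1ccc(OCOC)c(CC=C(C)C)c1OCOC)CO2 | intermediate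
24 | lithium alkoxide of the C8 (dimethylamino)(hydroxy)methyl adduct of 23 with DMF (hemiaminal carbon unassigned) | COc1cc(OCOC)c(C(O[Li])N(C)C)c2c1C[C@H](c1ccc(OCOC)c(CC=C(C)C)c1OCOC)CO2 | intermediate
25 | (3R)-3-[2,4-bis(methoxymethoxy)-3-(3-methylbut-2-en-1-yl)phenyl]-5-methoxy-7-(methoxymethoxy)chromane-8-carbaldehyde | COc1cc(OCOC)c(C=O)c2c1C[C@H](c1ccc(OCOC)c(CC=C(C)C)c1OCOC)CO2 | intermediate
26 | (3R)-3-[2,4-dihydroxy-3-(3-methylbut-2-en-1-yl)phenyl]-7-hydroxy-5-methoxychromane-8-carbaldehyde | COc1cc(O)c(C=O)c2c1C[C@H](c1ccc(O)c(CC=C(C)C)c1O)CO2 | target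

Total step count: 13.
Longest linear sequence: 9 steps (steps 5 to 13, from resorcinol 6); the ring A branch (steps 1 to 4) joins at step 10.

Steps most likely to fail

Step 12. Three processes could divert the reaction. After lithiation at C8 the triflyl group may migrate from oxygen to C8 (anionic thia-Fries shift) faster than triflate is lost. The alkoxide may attack the sulfonyl group before the aryne forms. The C8 aryllithium may be protonated before DMF reaches it. The fallback separates the two bond formations and uses known reactions only. It sets out from 20: the triflate is cleaved with Et4NOH in dioxane to the open-chain phenol F1, and Mitsunobu cyclodehydration (PPh3, DIAD, THF) closes the pyran to the 8-unsubstituted chromane F2. One equivalent of NBS in CH2Cl2 at −78 °C should then brominate the trioxygenated ring A at C8 and give the 8-bromochromane F3. C8 lies between the ring oxygen and the MOM ether and is less hindered than C6, as in 5,7-dialkoxyflavans, and ring B and the prenyl alkene are much less reactive. Bromine–lithium exchange with n-BuLi at −78 °C gives 23, and DMF quench returns to the route at 25.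

Step 13. Under protic acid the prenyl double bond may be protonated and the tertiary cation captured by the freed 2'- or 4'-hydroxyl group, closing a dimethylchromane ring on ring B; hydration of the alkene is a second possibility. The fallback avoids free Brønsted acid. It sets out from 25: Me3SiOTf with 2,2'-bipyridyl in CH2Cl2 at 0 °C exchanges the three aryl MOM ethers for silyl ethers, the bipyridyl taking up the methoxymethyl cation, to give the tris(trimethylsilyl) ether F4. Brief hydrolysis with water (or K2CO3 in MeOH) then frees the phenols and arrives at 26.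

Step 10. Substitution at the doubly ortho-substituted benzylic carbon of 5 by the hindered enolate 18 may be slow. Warming would then let the enolate fragment or the new α-aryl centre epimerise, and the bromide may ionise and self-condense. The fallback replaces the alkylation by condensation and catalytic asymmetric hydrogenation. It sets out from acid 14 and aldehyde 3: Perkin condensation (Ac2O, Et3N, 100 °C) should give the (E)-2,3-diarylacrylic acid F5. Carboxylate-directed hydrogenation with Ru(OAc)2(BINAP) in MeOH, which leaves isolated trisubstituted alkenes alone, gives the (R)-2,3-diarylpropanoic acid F6; the BINAP antipode is chosen in a trial run to deliver the (R) acid. Activation with isobutyl chloroformate and N-methylmorpholine gives the mixed carbonic anhydride F7, and NaBH4 reduction returns to the route at 20.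

Further compounds
F1 | step 12 | 2-{(2R)-2-[2,4-bis(methoxymethoxy)-3-(3-methylbut-2-en-1-yl)phenyl]-3-hydroxypropyl}-3-methoxy-5-(methoxymethoxy)phenol | COc1cc(OCOC)cc(O)c1C[C@H](c1ccc(OCOC)c(CC=C(C)C)c1OCOC)CO
F2 | step 12 | (3R)-3-[2,4-bis(methoxymethoxy)-3-(3-methylbut-2-en-1-yl)phenyl]-5-methoxy-7-(methoxymethoxy)chromane | COc1cc(OCOC)cc2c1C[C@H](c1ccc(OCOC)c(CC=C(C)C)c1OCOC)CO2
F3 | step 12 | (3R)-3-[2,4-bis(methoxymethoxy)-3-(3-methylbut-2-en-1-yl)phenyl]-8-bromo-5-methoxy-7-(methoxymethoxy)chromane | COc1cc(OCOC)c(Br)c2c1C[C@H](c1ccc(OCOC)c(CC=C(C)C)c1OCOC)CO2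
F4 | step 13 | (3R)-5-methoxy-7-(trimethylsilyloxy)-3-[3-(3-methylbut-2-en-1-yl)-2,4-bis(trimethylsilyloxy)phenyl]chromane-8-carbaldehyde | COc1cc(O[Si](C)(C)C)c(C=O)c2c1C[C@H](c1ccc(O[Si](C)(C)C)c(CC=C(C)C)c1O[Si](C)(C)C)CO2
F5 | step 10 | (E)-2-[2,4-bis(methoxymethoxy)-3-(3-methylbut-2-en-1-yl)phenyl]-3-[2-methoxy-4-(methoxymethoxy)-6-(trifluoromethylsulfonyloxy)phenyl]acrylic acid | OC(=O)/C(c1ccc(OCOC)c(CC=C(C)C)c1OCOC)=C/c1c(OC)cc(OCOC)cc1OS(=O)(=O)C(F)(F)F
F6 | step 10 | (2R)-2-[2,4-bis(methoxymethoxy)-3-(3-methylbut-2-en-1-yl)phenyl]-3-[2-methoxy-4-(methoxymethoxy)-6-(trifluoromethylsulfonyloxy)phenyl]propanoic acid | COc1cc(OCOC)cc(OS(=O)(=O)C(F)(F)F)c1C[C@H](c1ccc(OCOC)c(CC=C(C)C)c1OCOC)C(=O)O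
F7 | step 10 | mixed anhydride of acid F6 and isobutyl hydrogen carbonate | COc1cc(OCOC)cc(OS(=O)(=O)C(F)(F)F)c1C[C@H](c1ccc(OCOC)c(CC=C(C)C)c1OCOC)C(=O)OC(=O)OCC(C)C
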